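**Strategy.** Ring A is taken back to dimethyl squarate. Its four carbons become C6, C7, C8 and C8a, the contiguous oxygenated run of ring A in which the methoxy-bearing C7 and C8 lie between the para-related oxygens on C6 and C8a. A β-methoxyacrylate arm supplies C5 with its methoxyl, C4a and C4. Heating the resulting 4-alkenyl-4-silyloxycyclobutenone opens the four-membered ring to a dienylketene that forms the C4a–C8a bond and aromatises. This delivers the hexasubstituted benzoate with O6 silylated and O8a free in one operation. The ester carbon then acylates a MOM-protected ring B acetylide, and O8a closes ring C by 6-endo attack on the ynone.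

Key step: step 2

Remark: the target has no stereocentre. Compound 5 and the transient species 4, 7 and 14 each carry one stereocentre and are formed racemic; all of these centres later become sp2 carbons. The E descriptor of 3, 4 and 5 means methoxyl trans to the ester, with the lithium or ring carbon cis to it.

**Step 1**
Reactants: 1 methyl (E)-3-methoxyacrylate; 2 dimethyl squarate
Product: 5 methyl (E)-3-[1-(tert-butyldimethylsilyloxy)-2,3-dimethoxy-4-oxocyclobut-2-en-1-yl]-3-methoxyprop-2-enoate (racemic), via lithio acrylate 3 (not isolated), via lithium alkoxide 4 (not isolated)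
Conditions: LiN(iPr)2, THF, −90 °C; then 2, −78 °C; then TBSOTf, −78 → −40 °C; cold aq NaHCO3
Reagents that add atoms: tert-butyldimethylsilyl trifluoromethanesulfonate (TBSOTf), CC(C)(C)[Si](C)(C)OS(=O)(=O)C(F)(F)F
Why: Chelation-directed β-lithiation of the β-methoxyacrylate (the vinyl carbanion sits cis to the ester carbonyl, so the E geometry is kept), 1,2-addition of this vinyllithium to one of the two equivalent ketone carbonyls of the squarate and O-silylation of the tertiary lithium alkoxide with a silyl triflate are all established reaction types; the silylation is run cold and in situ to outrun 5-exo lactonisation onto the cis ester, and the new quaternary carbon is racemic because it later becomes an aromatic carbon.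

**Step 2**
Reactants: 5 methyl (E)-3-[1-(tert-butyldimethylsilyloxy)-2,3-dimethoxy-4-oxocyclobut-2-en-1-yl]-3-methoxyprop-2-enoate
Product: 8 methyl 3-(tert-butyldimethylsilyloxy)-6-hydroxy-2,4,5-trimethoxybenzoate, via dienylketene 6 (not isolated), via cyclohexadienone 7 (not isolated)
Conditions: toluene (degassed, 0.02 M), 110 °C, Ar
Reagents that add atoms: none
Why: Heating should trigger conrotatory 4π electrocyclic opening of the cyclobutenone bond between the ketone carbon and the silyloxy-bearing carbon to give dienylketene 6; the electrophilic ketene carbon is then joined, in a thermal disrotatory 6π electrocyclisation, to the acrylate α-carbon (the nucleophilic terminus of the push-pull enol ether), which forms the C4a–C8a bond and closes ring A as cyclohexadienone 7. The β-keto ester 7 should enolise at once to the phenol, so its single stereocentre at C4a, like the quaternary carbon of 5, is erased and no stereocontrol is needed. The closest known reaction type is the Moore-type thermal rearrangement of 4-alkenyl- and 4-aryl-4-oxycyclobutenones to hydroquinones, which shares its dienylketene with the Danheiser benzannulation. The selectivity required is torquoselectivity: the donor silyloxy group rotates outward, which places the alkenyl arm cis to the ketene, and closure is then possible at one carbon only. The silyl group has no migration path to the para oxygen, so O6 should stay protected while O8a appears as a free phenol hydrogen-bonded to the ester.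

**Step 3**
Reactants: 8 methyl 3-(tert-butyldimethylsilyloxy)-6-hydroxy-2,4,5-trimethoxybenzoate
Product: 9 3-(tert-butyldimethylsilyloxy)-6-hydroxy-N,2,4,5-tetramethoxy-N-methylbenzamide
Conditions: MeNHOMe·HCl, iPrMgCl (excess), THF, −20 °C → rt; aq NH4Cl
Reagents that add atoms: N,O-dimethylhydroxylamine hydrochloride, CNOC.Cl
Why: Weinreb amide formation by aminolysis of the ester with the chloromagnesium amide of N,O-dimethylhydroxylamine should proceed because the magnesium phenoxide formed first chelates and activates the neighbouring ester carbonyl, while the doubly flanked aryl silyl ether and the methyl ethers are inert to the amide base.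

**Step 4**
Reactants: 10 2-hydroxy-6-methoxybenzaldehyde
Product: 11 2-methoxy-6-(methoxymethoxy)benzaldehyde
Conditions: MOMCl, iPr2NEt, CH2Cl2, 0 °C → rt
Reagents that add atoms: chloromethyl methyl ether (MOMCl), COCCl
Why: Base-mediated O-alkylation of the phenol with the α-chloro ether (MOM protection, a Williamson-type etherification) masks O2' with a group that survives organolithium, amine and fluoride conditions and leaves under mild acid.

**Step 5**
Reactants: 11 2-methoxy-6-(methoxymethoxy)benzaldehyde
Product: 12 2-ethynyl-1-methoxy-3-(methoxymethoxy)benzene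
Conditions: dimethyl (1-diazo-2-oxopropyl)phosphonate, K2CO3, MeOH, rt
Reagents that add atoms: dimethyl (1-diazo-2-oxopropyl)phosphonate (Ohira–Bestmann reagent), COP(=O)(OC)C(=[N+]=[N-])C(C)=O
Why: Seyferth–Gilbert homologation in the Ohira–Bestmann variant converts the aldehyde into the terminal alkyne through Horner–Wadsworth–Emmons olefination by the diazomethylphosphonate anion generated in situ, loss of N2 and 1,2-hydrogen shift, under K2CO3/MeOH conditions that the MOM and methyl ethers tolerate.

**Step 6**
Reactants: 9 3-(tert-butyldimethylsilyloxy)-6-hydroxy-N,2,4,5-tetramethoxy-N-methylbenzamide; 12 2-ethynyl-1-methoxy-3-(methoxymethoxy)benzene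
Product: 15 1-[3-(tert-butyldimethylsilyloxy)-6-hydroxy-2,4,5-trimethoxyphenyl]-3-[2-methoxy-6-(methoxymethoxy)phenyl]prop-2-yn-1-one, via lithium acetylide 13 (not isolated), via dilithium hemiaminal adduct 14 (not isolated)
Conditions: 12 (2.6 equiv), n-BuLi (2.5 equiv), THF, −78 °C; then 9, −78 → 0 °C; aq NH4Cl
Reagents that add atoms: none
Why: Weinreb ketone synthesis: one equivalent of acetylide 13 deprotonates the phenol and a further equivalent adds to the amide to give the N-methoxy-chelated tetrahedral adduct 14, which collapses only on aqueous work-up so that the ynone is never exposed to the nucleophile; the carbinol centre of 14 is transient and racemic.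

**Step 7**
Reactants: 15 1-[3-(tert-butyldimethylsilyloxy)-6-hydroxy-2,4,5-trimethoxyphenyl]-3-[2-methoxy-6-(methoxymethoxy)phenyl]prop-2-yn-1-one
Product: 17 6-(tert-butyldimethylsilyloxy)-5,7,8-trimethoxy-2-[2-methoxy-6-(methoxymethoxy)phenyl]chromen-4-one, via enaminone 16 (not isolated)
Conditions: Et2NH, EtOH, rt → 60 °C
Reagents that add atoms: none
Why: Conjugate addition of diethylamine to the ynone gives β-enaminone 16, and intramolecular addition–elimination by the O8a phenol (net 6-endo-dig oxa-Michael cyclisation) expels the amine and closes pyranone ring C, a pathway that bypasses 5-exo closure to the aurone, while O2' remains MOM-blocked so that only O8a can cyclise.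

**Step 8**
Reactants: 17 6-(tert-butyldimethylsilyloxy)-5,7,8-trimethoxy-2-[2-methoxy-6-(methoxymethoxy)phenyl]chromen-4-one
Product: 19 6,2'-dihydroxy-5,7,8,6'-tetramethoxyflavone, via 6-hydroxy MOM flavone 18 (not isolated)
Conditions: Bu4NF, THF, 0 °C; then 3 M HCl, MeOH, 50 °C
Reagents that add atoms: none
Why: Fluoride-induced cleavage of the aryl silyl ether followed by acid-catalysed transacetalisation of the MOM ether with methanol are standard deprotections that leave the four aryl methyl ethers, including the peri 5-methoxyl, and the pyranone untouched.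

**Compound list**
1 | methyl (E)-3-methoxyacrylate | CO/C=C/C(=O)OC | starting material
2 | dimethyl squarate (3,4-dimethoxycyclobut-3-ene-1,2-dione) | COC1=C(OC)C(=O)C1=O | starting material
3 | methyl (E)-3-lithio-3-methoxyprop-2-enoate (lithium cis to the ester) | CO/C([Li])=C/C(=O)OC | intermediate
4 | lithium 1-[(E)-1,3-dimethoxy-3-oxoprop-1-en-1-yl]-2,3-dimethoxy-4-oxocyclobut-2-en-1-olate (racemic) | COC(=O)/C=C(/OC)C1([O-])C(OC)=C(OC)C1=O.[Li+] | intermediate
5 | methyl (E)-3-[1-(tert-butyldimethylsilyloxy)-2,3-dimethoxy-4-oxocyclobut-2-en-1-yl]-3-methoxyprop-2-enoate (racemic) | COC(=O)/C=C(/OC)C1(O[Si](C)(C)C(C)(C)C)C(OC)=C(OC)C1=O | intermediate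
6 | methyl (2E,4Z)-4-(tert-butyldimethylsilyloxy)-3,5,6-trimethoxy-7-oxohepta-2,4,6-trienoate (dienylketene) | COC(=O)/C=C(OC)\C(O[Si](C)(C)C(C)(C)C)=C(OC)/C(OC)=C=O | intermediate
7 | methyl 3-(tert-butyldimethylsilyloxy)-2,4,5-trimethoxy-6-oxocyclohexa-2,4-diene-1-carboxylate (racemic) | COC(=O)C1C(=O)C(OC)=C(OC)C(O[Si](C)(C)C(C)(C)C)=C1OC | intermediate
8 | methyl 3-(tert-butyldimethylsilyloxy)-6-hydroxy-2,4,5-trimethoxybenzoate | COC(=O)c1c(O)c(OC)c(OC)c(O[Si](C)(C)C(C)(C)C)c1OC | intermediate
9 | 3-(tert-butyldimethylsilyloxy)-6-hydroxy-N,2,4,5-tetramethoxy-N-methylbenzamide | CON(C)C(=O)c1c(O)c(OC)c(OC)c(O[Si](C)(C)C(C)(C)C)c1OC | intermediate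
10 | 2-hydroxy-6-methoxybenzaldehyde | COc1cccc(O)c1C=O | starting material
11 | 2-methoxy-6-(methoxymethoxy)benzaldehyde | COCOc1cccc(OC)c1C=O | intermediate
12 | 2-ethynyl-1-methoxy-3-(methoxymethoxy)benzene | COCOc1cccc(OC)c1C#C | intermediate
13 | lithium [2-methoxy-6-(methoxymethoxy)phenyl]acetylide | COCOc1cccc(OC)c1C#C[Li] | intermediate
14 | dilithium salt of the tetrahedral adduct of 13 with the phenoxide of 9 (racemic) | CON(C)C([O-])(C#Cc1c(OC)cccc1OCOC)c1c([O-])c(OC)c(OC)c(O[Si](C)(C)C(C)(C)C)c1OC.[Li+].[Li+] | intermediate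
15 | 1-[3-(tert-butyldimethylsilyloxy)-6-hydroxy-2,4,5-trimethoxyphenyl]-3-[2-methoxy-6-(methoxymethoxy)phenyl]prop-2-yn-1-one | COCOc1cccc(OC)c1C#CC(=O)c1c(O)c(OC)c(OC)c(O[Si](C)(C)C(C)(C)C)c1OC | intermediate
16 | (E)-3-(diethylamino)-1-[3-(tert-butyldimethylsilyloxy)-6-hydroxy-2,4,5-trimethoxyphenyl]-3-[2-methoxy-6-(methoxymethoxy)phenyl]prop-2-en-1-one (E isomer expected; either isomer would cyclise) | CCN(CC)/C(=C/C(=O)c1c(O)c(OC)c(OC)c(O[Si](C)(C)C(C)(C)C)c1OC)c1c(OC)cccc1OCOC | intermediate
17 | 6-(tert-butyldimethylsilyloxy)-5,7,8-trimethoxy-2-[2-methoxy-6-(methoxymethoxy)phenyl]chromen-4-one | COCOc1cccc(OC)c1-c1cc(=O)c2c(OC)c(O[Si](C)(C)C(C)(C)C)c(OC)c(OC)c2o1 | intermediate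
18 | 6-hydroxy-5,7,8-trimethoxy-2-[2-methoxy-6-(methoxymethoxy)phenyl]chromen-4-one | COCOc1cccc(OC)c1-c1cc(=O)c2c(OC)c(O)c(OC)c(OC)c2o1 | intermediate
19 | 6,2'-dihydroxy-5,7,8,6'-tetramethoxyflavone (6-hydroxy-2-(2-hydroxy-6-methoxyphenyl)-5,7,8-trimethoxychromen-4-one) | COc1cccc(O)c1-c1cc(=O)c2c(OC)c(O)c(OC)c(OC)c2o1 | target

**Step count.** Total: 8 steps. Longest linear sequence: 6 steps (steps 1, 2, 3, 6, 7, 8, from 1 and 2 to 19). The ring B branch (steps 4 and 5) joins at step 6.

**Steps most likely to fail**

1. Step 1. The lithium alkoxide 4 may lactonise onto the cis ester before it is silylated, giving a spiro-butenolide that cannot benzannulate, or the lithiated acrylate may decompose above about −80 °C.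

2. Step 3. Acyl substitution may stall at an ester carbonyl flanked by two ortho substituents and tied up in a phenoxide chelate, with slow erosion of the aryl silyl ether on prolonged exposure. The fallback sets out from 8 and comes back at 15, so it also bypasses step 6. Reduction with iBu2AlH (CH2Cl2, −78 → 0 °C) should give 4-(tert-butyldimethylsilyloxy)-2-(hydroxymethyl)-3,5,6-trimethoxyphenol F1. Benzylic oxidation with MnO2 (CH2Cl2, rt) should give 3-(tert-butyldimethylsilyloxy)-6-hydroxy-2,4,5-trimethoxybenzaldehyde F2. Addition of acetylide 13 (2.5 equiv, THF, −78 °C) to this much more electrophilic carbonyl should give racemic 1-[3-(tert-butyldimethylsilyloxy)-6-hydroxy-2,4,5-trimethoxyphenyl]-3-[2-methoxy-6-(methoxymethoxy)phenyl]prop-2-yn-1-ol F3. A second MnO2 oxidation of this propargylic benzylic alcohol should give ynone 15.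

3. Step 6. The acetylide may add incompletely to a hindered amide that is deactivated by the neighbouring phenoxide, returning 9 or leading to N–O cleavage of the amide. The fallback sets out from 9 and comes back at 18. The phenol would be silylated (TBSOTf, 2,6-lutidine, CH2Cl2, 0 °C) to 3,6-bis(tert-butyldimethylsilyloxy)-N,2,4,5-tetramethoxy-N-methylbenzamide F4. This amide carries no anionic neighbour and should take up acetylide 13 (THF, −78 → 0 °C) to give 1-[3,6-bis(tert-butyldimethylsilyloxy)-2,4,5-trimethoxyphenyl]-3-[2-methoxy-6-(methoxymethoxy)phenyl]prop-2-yn-1-one F5. Fluoride under aprotic conditions (KF, 18-crown-6, DMF, rt) should then remove both silyl groups, and the liberated O8a phenoxide should close 6-endo onto the ynone. After work-up this gives 18, which enters the acid stage of step 8.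

**Further compounds**
F1 | step 3 | 4-(tert-butyldimethylsilyloxy)-2-(hydroxymethyl)-3,5,6-trimethoxyphenol | OCc1c(O)c(OC)c(OC)c(O[Si](C)(C)C(C)(C)C)c1OC
F2 | step 3 | 3-(tert-butyldimethylsilyloxy)-6-hydroxy-2,4,5-trimethoxybenzaldehyde | O=Cc1c(O)c(OC)c(OC)c(O[Si](C)(C)C(C)(C)C)c1OC
F3 | step 3 | 1-[3-(tert-butyldimethylsilyloxy)-6-hydroxy-2,4,5-trimethoxyphenyl]-3-[2-methoxy-6-(methoxymethoxy)phenyl]prop-2-yn-1-ol (racemic) | COCOc1cccc(OC)c1C#CC(O)c1c(O)c(OC)c(OC)c(O[Si](C)(C)C(C)(C)C)c1OC
F4 | step 6 | 3,6-bis(tert-butyldimethylsilyloxy)-N,2,4,5-tetramethoxy-N-methylbenzamide | CON(C)C(=O)c1c(O[Si](C)(C)C(C)(C)C)c(OC)c(OC)c(O[Si](C)(C)C(C)(C)C)c1OC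
F5 | step 6 | 1-[3,6-bis(tert-butyldimethylsilyloxy)-2,4,5-trimethoxyphenyl]-3-[2-methoxy-6-(methoxymethoxy)phenyl]prop-2-yn-1-one | COCOc1cccc(OC)c1C#CC(=O)c1c(O[Si](C)(C)C(C)(C)C)c(OC)c(OC)c(O[Si](C)(C)C(C)(C)C)c1OC
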